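The non-aromatic six-membered ring (C1, C2, C3, C4, C4a, C8a) holds a 1,4-relationship between C4 and the hydroxymethyl carbon on C2. At the ketone/ester oxidation level this is a γ-keto ester, the signature of a β-keto ester homologated by one carbon. The ring is therefore built first as a five-membered ring: a catalytic asymmetric Nazarov cyclisation gives a 3-aryl-1-indanone-2-carboxylate and sets the diarylmethine centre (C1). A zinc-carbenoid ring expansion then inserts CH2, the future C3, between the ketone carbon (future C4) and C2, delivering the 4-aryl-1-tetralone-3-carboxylate. Diethoxymethylation at C3, hydride reduction and acid-induced dehydration with loss of the phenol protecting group complete the enal.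

Key step: step 3

Remark: ring atoms are numbered above as in a 1-aryl-1,2-dihydronaphthalene (C1 CHAr, C2 CHCH2OH, C3 C(CHO), C4 =CH), whereas the systematic name of 10 numbers from the aldehyde; the (R,R)-ligand of step 2 is assumed to lead to the (3S) series (its antipode is used if the sense of induction is the reverse); the transient centres C3 of 8 and C1/C2 of 9 form as mixtures, are removed in step 5 and are left undefined in the SMILES.

Step 1
Reactants: 1 ethyl 3-(3,4-dimethoxyphenyl)-3-oxopropanoate; 2 3-methoxy-4-(methoxymethoxy)benzaldehyde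
Product: 3 ethyl (E)-2-(3,4-dimethoxybenzoyl)-3-[3-methoxy-4-(methoxymethoxy)phenyl]prop-2-enoate
Conditions: piperidine (0.1 equiv), AcOH (0.1 equiv), toluene, reflux, Dean–Stark; E isomer purified by crystallisation
Reagents that add atoms: none
Why: Knoevenagel condensation of the doubly activated methylene of 1 with the aryl aldehyde under piperidinium acetate catalysis is driven by azeotropic removal of water and should give mainly the E alkylidene β-keto ester, which is carried on as a single geometry so that one defined pentadienyl cation enters the stereodefining step; no stereocentre is formed.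

Step 2
Reactants: 3
Product: 4 ethyl (2R,3S)-5,6-dimethoxy-3-[3-methoxy-4-(methoxymethoxy)phenyl]-1-oxo-2,3-dihydro-1H-indene-2-carboxylate (trans)
Conditions: Cu(OTf)2 (10 mol %), 2,2'-isopropylidenebis[(4R)-4-phenyl-2-oxazoline] (11 mol %), ClCH2CH2Cl, 40 °C
Reagents that add atoms: none
Why: Catalytic asymmetric Nazarov cyclisation, in which two-point binding of the β-keto ester to the Cu(II)–bis(oxazoline) Lewis acid generates the pentadienyl cation and conrotatory 4π-electrocyclisation onto the veratroyl carbon para to its 3-methoxy group followed by rearomatisation gives the indanone, the C2-symmetric ligand biasing the sense of conrotation and thereby setting the aryl-bearing C3 centre (S), while C2 settles trans through the enol of the β-keto ester.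

Step 3
Reactants: 4
Product: 7 ethyl (1S,2S)-6,7-dimethoxy-1-[3-methoxy-4-(methoxymethoxy)phenyl]-4-oxo-1,2,3,4-tetrahydronaphthalene-2-carboxylate (trans), via zinc cyclopropanolate 5 (not isolated), via C2-epimeric keto ester 6 (not isolated)
Conditions: Et2Zn (3 equiv), CH2I2 (3 equiv), CH2Cl2, 0 °C → rt; aq NH4Cl; crude, NaOEt (0.3 equiv), EtOH, rt, N2
Reagents that add atoms: diiodomethane, ICI
Why: Diethylzinc converts 4 into its zinc enolate, which is C-alkylated at C2 (indanone numbering) by EtZnCH2I on the face anti to the C3 aryl group; the zinc homoenolate so formed adds to the adjacent ketone to give donor–acceptor cyclopropanolate 5, and cleavage of its internal bond (the old C1–C2 bond) gives the ring-expanded zinc ester enolate, protonated on work-up to 6. The closest known reaction type is the zinc-carbenoid homologation of β-keto esters to γ-keto esters in its ring-expansion form on cyclic β-keto esters (the ionic counterpart of the Dowd–Beckwith expansion). The six-membered carbocycle is not closed by a cyclisation: it arises from the five-membered indanone ring by a 3-exo-trig closure to the fused cyclopropane followed by fragmentation of the shared bond, which inserts the carbenoid CH2 between the ketone carbon and C2. The aryl-bearing centre is untouched and stays S; the ester-bearing centre passes through the enolate and is then set by thermodynamic control, ethoxide in ethanol equilibrating 6 to the trans (1S,2S) ester 7, in which aryl and ester avoid the gauche interaction of the cis isomer. The step needs fragmentation of the internal rather than a peripheral cyclopropane bond and C- rather than O-alkylation of the enolate; the first is secured because only internal cleavage gives an ester-stabilised enolate and releases the bicyclo[3.1.0] strain, the second is the normal course of zinc enolates with this carbenoid.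

Step 4
Reactants: 7
Product: 8 ethyl (1S,2R)-3-(diethoxymethyl)-6,7-dimethoxy-1-[3-methoxy-4-(methoxymethoxy)phenyl]-4-oxo-1,2,3,4-tetrahydronaphthalene-2-carboxylate (C3 epimers)
Conditions: HC(OEt)3, BF3·OEt2, CH2Cl2, −30 °C → 0 °C; then 7, iPr2NEt, −78 °C → −20 °C
Reagents that add atoms: triethyl orthoformate, CCOC(OCC)OCC
Why: Mock-type α-diethoxymethylation of a ketone, in which the amine-generated enol derivative of the aryl ketone attacks the preformed diethoxycarbenium ion at the only ketone α-position (C3) at low temperature without enolising the ester-bearing C2, so that the trans C1/C2 relationship is kept, the new C3 centre (expected anti to the ester) being inconsequential because it becomes sp2 in step 5.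

Step 5
Reactants: 8
Product: 10 (3R,4S)-4-(4-hydroxy-3-methoxyphenyl)-3-(hydroxymethyl)-6,7-dimethoxy-3,4-dihydronaphthalene-2-carbaldehyde (target), via diol acetal 9 (not isolated)
Conditions: LiAlH4, THF, 0 °C → rt; quench, then 3 M aq HCl, THF, 45 °C, N2
Reagents that add atoms: water, O
Why: Hydride reduction followed by acetal hydrolysis and β-elimination, in which LiAlH4 reduces ketone and ester while acetal and MOM ether survive, and aqueous HCl then unmasks the aldehyde, dehydrates the p-methoxy-activated benzylic β-hydroxy aldehyde to the arene-conjugated enal and hydrolyses the aryl MOM ether, the two existing stereocentres being safe because neither C–H is acidified by the enal.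

Compound list
1 | ethyl 3-(3,4-dimethoxyphenyl)-3-oxopropanoate | CCOC(=O)CC(=O)c1ccc(OC)c(OC)c1 | starting material
2 | 3-methoxy-4-(methoxymethoxy)benzaldehyde (vanillin MOM ether) | COCOc1ccc(C=O)cc1OC | starting material
3 | ethyl (E)-2-(3,4-dimethoxybenzoyl)-3-[3-methoxy-4-(methoxymethoxy)phenyl]prop-2-enoate | CCOC(=O)/C(=C/c1ccc(OCOC)c(OC)c1)C(=O)c1ccc(OC)c(OC)c1 | intermediate
4 | ethyl (2R,3S)-5,6-dimethoxy-3-[3-methoxy-4-(methoxymethoxy)phenyl]-1-oxo-2,3-dihydro-1H-indene-2-carboxylate (trans) | COCOc1ccc([C@H]2c3cc(OC)c(OC)cc3C(=O)[C@@H]2C(=O)OCC)cc1OC | intermediate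
5 | ethylzinc cyclopropanolate: cyclopropane fused across C1–C2 of the indane, CH2 anti to the C3 aryl group, O–Zn on C1, ester on C2 (not isolated) | COCOc1ccc([C@H]2c3cc(OC)c(OC)cc3[C@]4(O[Zn]CC)C[C@]24C(=O)OCC)cc1OC | intermediate
6 | ethyl (1S)-6,7-dimethoxy-1-[3-methoxy-4-(methoxymethoxy)phenyl]-4-oxo-1,2,3,4-tetrahydronaphthalene-2-carboxylate, C2 epimer mixture (not isolated) | COCOc1ccc([C@H]2c3cc(OC)c(OC)cc3C(=O)CC2C(=O)OCC)cc1OC | intermediate
7 | ethyl (1S,2S)-6,7-dimethoxy-1-[3-methoxy-4-(methoxymethoxy)phenyl]-4-oxo-1,2,3,4-tetrahydronaphthalene-2-carboxylate (trans) | COCOc1ccc([C@H]2c3cc(OC)c(OC)cc3C(=O)C[C@@H]2C(=O)OCC)cc1OC | intermediate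
8 | ethyl (1S,2R)-3-(diethoxymethyl)-6,7-dimethoxy-1-[3-methoxy-4-(methoxymethoxy)phenyl]-4-oxo-1,2,3,4-tetrahydronaphthalene-2-carboxylate (C3 epimers) | COCOc1ccc([C@H]2c3cc(OC)c(OC)cc3C(=O)C(C(OCC)OCC)[C@@H]2C(=O)OCC)cc1OC | intermediate
9 | (3R,4S)-2-(diethoxymethyl)-3-(hydroxymethyl)-6,7-dimethoxy-4-[3-methoxy-4-(methoxymethoxy)phenyl]-1,2,3,4-tetrahydronaphthalen-1-ol, C1/C2 epimers (not isolated) | COCOc1ccc([C@H]2c3cc(OC)c(OC)cc3C(O)C(C(OCC)OCC)[C@@H]2CO)cc1OC | intermediate
10 | (3R,4S)-4-(4-hydroxy-3-methoxyphenyl)-3-(hydroxymethyl)-6,7-dimethoxy-3,4-dihydronaphthalene-2-carbaldehyde | COc1cc([C@H]2c3cc(OC)c(OC)cc3C=C(C=O)[C@@H]2CO)ccc1O | target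

Total step count: 5
Longest linear sequence: 5 steps (1/2 → 3 → 4 → 7 → 8 → 10)

Steps most likely to fail

Step 2. The chiral copper complex may turn over slowly on an aroyl ring that has only one methoxy group para to the ring-closing carbon, may control the sense of conrotation poorly, or may strip the MOM group. The fallback builds the same indanone by a ligand-controlled conjugate addition; it sets out from 2 and comes back at 4. Claisen–Schmidt condensation of 2 with 1-(2-bromo-4,5-dimethoxyphenyl)ethanone (CC(=O)c1cc(OC)c(OC)cc1Br; NaOH, EtOH, rt) should give (E)-1-(2-bromo-4,5-dimethoxyphenyl)-3-[3-methoxy-4-(methoxymethoxy)phenyl]prop-2-en-1-one F1. Miyaura borylation (B2pin2, Pd(dppf)Cl2, KOAc, dioxane, 80 °C) should give the corresponding 2-(pinacolboryl) chalcone F2. Rh(I)-catalysed asymmetric intramolecular 1,4-addition ([Rh(C2H4)2Cl]2, chiral phosphoramidite, aq K3PO4, toluene) should close (S)-5,6-dimethoxy-3-[3-methoxy-4-(methoxymethoxy)phenyl]indan-1-one F3, the stereocentre being set by the ligand in the carborhodation of the enone. C-Acylation (NaH, diethyl carbonate, THF, reflux) then returns to 4.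

Step 3. C-Alkylation of the hindered tertiary zinc enolate next to the C3 aryl group may be sluggish, excess carbenoid may homologate the product enolate a second time, and the cis/trans equilibrium at C2 may be less one-sided than expected. The fallback is the radical (Dowd–Beckwith) ring expansion; it sets out from 4 and comes back at 6. Alkylation of 4 (NaH, CH2Br2, THF–DMPU, 50 °C) should give ethyl (2R,3S)-2-(bromomethyl)-5,6-dimethoxy-3-[3-methoxy-4-(methoxymethoxy)phenyl]-1-oxo-2,3-dihydro-1H-indene-2-carboxylate F4, with the bromomethyl group anti to the aryl group. Slow addition of Bu3SnH with AIBN in refluxing benzene should generate the primary radical, which adds to the ketone carbonyl; the cyclopropyloxy radical fragments to the ester-stabilised ring-expanded radical, and hydrogen transfer gives 6, which is equilibrated to 7 as in step 3.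

Step 4. The carbenium ion may attack the electron-rich MOM-bearing ring or exchange with the MOM acetal, or the hindered ketone may enolise too slowly. The fallback uses a Claisen formylation and the enol ether route to the enal; it sets out from 7 and comes back at 10. Formylation (NaH, HCO2Et, THF, 0 °C → rt) should give ethyl (1S,2R)-3-(hydroxymethylidene)-6,7-dimethoxy-1-[3-methoxy-4-(methoxymethoxy)phenyl]-4-oxo-1,2,3,4-tetrahydronaphthalene-2-carboxylate F5. O-Alkylation (2-iodopropane, K2CO3, acetone, reflux) should give the (E)-isopropoxymethylidene ketone F6. LiAlH4 (THF, 0 °C) should reduce ketone (1,2) and ester to the allylic alcohol enol ether diol F7, which is not isolated; 3 M aq HCl in THF at 45 °C should then hydrolyse the vinylogous hemiacetal with allylic transposition and remove the MOM group to give 10.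

Further compounds
F1 | step 2 | (E)-1-(2-bromo-4,5-dimethoxyphenyl)-3-[3-methoxy-4-(methoxymethoxy)phenyl]prop-2-en-1-one | COCOc1ccc(/C=C/C(=O)c2cc(OC)c(OC)cc2Br)cc1OC
F2 | step 2 | (E)-1-[4,5-dimethoxy-2-(4,4,5,5-tetramethyl-1,3,2-dioxaborolan-2-yl)phenyl]-3-[3-methoxy-4-(methoxymethoxy)phenyl]prop-2-en-1-one | COCOc1ccc(/C=C/C(=O)c2cc(OC)c(OC)cc2B3OC(C)(C)C(C)(C)O3)cc1OC
F3 | step 2 | (S)-5,6-dimethoxy-3-[3-methoxy-4-(methoxymethoxy)phenyl]-2,3-dihydro-1H-inden-1-one | COCOc1ccc([C@H]2c3cc(OC)c(OC)cc3C(=O)C2)cc1OC
F4 | step 3 | ethyl (2R,3S)-2-(bromomethyl)-5,6-dimethoxy-3-[3-methoxy-4-(methoxymethoxy)phenyl]-1-oxo-2,3-dihydro-1H-indene-2-carboxylate | COCOc1ccc([C@H]2c3cc(OC)c(OC)cc3C(=O)[C@]2(C(=O)OCC)CBr)cc1OC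
F5 | step 4 | ethyl (1S,2R)-3-(hydroxymethylidene)-6,7-dimethoxy-1-[3-methoxy-4-(methoxymethoxy)phenyl]-4-oxo-1,2,3,4-tetrahydronaphthalene-2-carboxylate (enol geometry not fixed) | COCOc1ccc([C@H]2c3cc(OC)c(OC)cc3C(=O)C(=CO)[C@@H]2C(=O)OCC)cc1OC
F6 | step 4 | ethyl (1S,2R,3E)-6,7-dimethoxy-1-[3-methoxy-4-(methoxymethoxy)phenyl]-4-oxo-3-[(propan-2-yloxy)methylidene]-1,2,3,4-tetrahydronaphthalene-2-carboxylate | COCOc1ccc([C@H]2c3cc(OC)c(OC)cc3C(=O)/C(=C/OC(C)C)[C@@H]2C(=O)OCC)cc1OC
F7 | step 4 | (2E,3R,4S)-3-(hydroxymethyl)-6,7-dimethoxy-4-[3-methoxy-4-(methoxymethoxy)phenyl]-2-[(propan-2-yloxy)methylidene]-1,2,3,4-tetrahydronaphthalen-1-ol, C1 epimers (not isolated) | COCOc1ccc([C@H]2c3cc(OC)c(OC)cc3C(O)/C(=C/OC(C)C)[C@@H]2CO)cc1OC
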